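## Retrosynthetic overview
1. Ring C, formed last: break O1–C2. The flavanone is the 6-endo oxa-Michael isomer of the unprotected (E)-3'-prenyl-2',4',6'-trihydroxy-4-methoxychalcone. It is closed through the 6'-OH under a chiral bifunctional catalyst (chalcone isomerase logic), and this sets C2 as S.
2. Ring A, formed before it: break C1'–C2' of the chalcone. This is the C6-to-C1 Claisen folding of a linear 4-methoxycinnamoyl tetraketide methyl ester (chalcone synthase logic), released in situ from a 4-hydroxy-2-pyrone.
3. Starter/triketide bond: the pyrone comes from the 6-methyl carbanion of 3-prenyl triacetic acid lactone and methyl 4-methoxycinnamate.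
4. Prenyl group: it goes on C3 of triacetic acid lactone, which maps to C2 of the tetraketide, C3' of the chalcone and C6 of the flavanone. It also blocks the competing stilbene-type C2-to-C7 aldol folding.
5. Ring order: ring B is bought, the pyrone serves as the masked chain, then ring A forms, then ring C. There are no protecting groups and three steps.

Assumption: the quinidine-derived thiourea is taken to give the (2S) series. The sense is read from the CD spectrum of the first run (2S: positive band near 330 nm, negative band near 290 nm). If the sign is reversed, the quinine-derived pseudoenantiomer takes its place.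

## Route

Step 1
Reactants: 1 4-hydroxy-6-methyl-2H-pyran-2-one (triacetic acid lactone); 2 3-methylbut-2-en-1-yl acetate (prenyl acetate)
Product: 3 4-hydroxy-6-methyl-3-(3-methylbut-2-en-1-yl)-2H-pyran-2-one
Conditions: 1 (1.3 equiv), Pd(PPh3)4 (3 mol%), Et3N (1.3 equiv), THF, 60 °C, 12 h; acidic work-up, crystallise
Reagents that add atoms: none
Why: Tsuji–Trost allylic alkylation, in which zerovalent palladium ionises 2 to the 1,1-dimethyl-π-allyl complex, the soft C3 carbon of the acidic pyrone (pKa about 5) attacks the unhindered CH2 terminus to give the linear prenyl group, and any kinetically formed 4-O-prenyl ether is re-ionised and funnelled to the thermodynamic C3 product; no stereocentre is formed.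

Step 2
Reactants: 3 4-hydroxy-6-methyl-3-(3-methylbut-2-en-1-yl)-2H-pyran-2-one; 4 methyl (E)-3-(4-methoxyphenyl)prop-2-enoate (methyl 4-methoxycinnamate)
Product: 6 4-hydroxy-6-[(3E)-4-(4-methoxyphenyl)-2-oxobut-3-en-1-yl]-3-(3-methylbut-2-en-1-yl)-2H-pyran-2-one, via dilithio dianion 5 (not isolated)
Conditions: 3 (2.0 equiv), LiN(iPr)2 (4.1 equiv), THF–DMPU, −78 °C, 1 h; then 4 (1.0 equiv), −78 to −20 °C; 1 M HCl; excess 3 recovered
Reagents that add atoms: none
Why: Claisen-type acylation of a 4-hydroxy-2-pyrone dianion, in which the second deprotonation takes place at the vinylogous 6-methyl group, this most basic carbon attacks the ester carbonyl of the electron-rich and poorly Michael-accepting cinnamate in the 1,2 sense, and the second equivalent of 5 deprotonates the more acidic product so that it is not attacked again; no stereocentre is formed.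

Step 3
Reactants: 6 4-hydroxy-6-[(3E)-4-(4-methoxyphenyl)-2-oxobut-3-en-1-yl]-3-(3-methylbut-2-en-1-yl)-2H-pyran-2-one
Product: 9 (2S)-5,7-dihydroxy-2-(4-methoxyphenyl)-6-(3-methylbut-2-en-1-yl)-2,3-dihydro-4H-chromen-4-one, via tetraketide methyl ester 7 (not isolated), via prenylated chalcone 8 (not isolated)
Conditions: Mg(OMe)2 (5 equiv), MeOH, reflux, Ar, 12 h; then 50% aq KOH, 20 °C, 15 min; pour into ice-cold 3 M HCl, extract CH2Cl2, cold pH 6.5 phosphate wash, swap to toluene below 25 °C; then N-[3,5-bis(trifluoromethyl)phenyl]-N'-[(9R)-6'-methoxycinchonan-9-yl]thiourea (quinidine-derived, 10 mol%), toluene–CH2Cl2 9:1, 0.05 M, −20 °C, 72 h; AcOH quench, SiO2 (removes minor regioisomer), recrystallise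
Reagents that add atoms: none
Why: Proposed new method: Mg(OMe)2 opens the lactone to the chelated tetraketide ester 7, whose only aromatising folding is the C6-to-C1 Claisen (Dieckmann-type) cyclisation with loss of methanol because the prenyl group leaves C2 unable to aromatise after a C2-to-C7 aldol (closest known reaction: base- or Mg(OMe)2-induced cyclisation of 3,5,7-triketo esters and 6-acylmethyl-4-hydroxy-2-pyrones to acylphloroglucinols), concentrated KOH then re-opens any flavanone formed in the pot (classical flavanone-to-chalcone opening) so that only achiral 8 meets the catalyst, and in the apolar medium the quinuclidine nitrogen takes the proton of the unhindered 6'-OH while the thiourea N–H bonds hold the carbonyl oxygen that stays chelated to the prenyl-buttressed 2'-OH, so that O6' adds to the Si face of C-β in a 6-endo-trig oxa-Michael closure that gives the 6-prenyl regioisomer and sets C2 as S (closest known reaction: cinchona-thiourea-catalysed enantioselective cyclisation of 2'-hydroxychalcones to flavanones; new here are the unprotected trihydroxy substrate and the choice between two ortho hydroxyls).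

Nothing follows step 3. The base-labile C2 centre therefore meets only cold, weakly basic catalysis, an acid quench and neutral crystallisation.

## Compound list
1 | 4-hydroxy-6-methyl-2H-pyran-2-one (triacetic acid lactone) | CC1=CC(O)=CC(=O)O1 | starting material
2 | 3-methylbut-2-en-1-yl acetate (prenyl acetate) | CC(=O)OCC=C(C)C | starting material
3 | 4-hydroxy-6-methyl-3-(3-methylbut-2-en-1-yl)-2H-pyran-2-one | CC1=CC(O)=C(CC=C(C)C)C(=O)O1 | intermediate
4 | methyl (E)-3-(4-methoxyphenyl)prop-2-enoate | COC(=O)/C=C/c1ccc(OC)cc1 | starting material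
5 | dilithio dianion of 3 (4-olate, carbanion at the 6-CH2) | [Li+].[Li+].[CH2-]C1=CC([O-])=C(CC=C(C)C)C(=O)O1 | intermediate
6 | 4-hydroxy-6-[(3E)-4-(4-methoxyphenyl)-2-oxobut-3-en-1-yl]-3-(3-methylbut-2-en-1-yl)-2H-pyran-2-one | COc1ccc(/C=C/C(=O)CC2=CC(O)=C(CC=C(C)C)C(=O)O2)cc1 | intermediate
7 | methyl (8E)-9-(4-methoxyphenyl)-2-(3-methylbut-2-en-1-yl)-3,5,7-trioxonon-8-enoate (C2 epimerisable, present as magnesium enolate) | COC(=O)C(CC=C(C)C)C(=O)CC(=O)CC(=O)/C=C/c1ccc(OC)cc1 | intermediate
8 | (E)-3-(4-methoxyphenyl)-1-[2,4,6-trihydroxy-3-(3-methylbut-2-en-1-yl)phenyl]prop-2-en-1-one | COc1ccc(/C=C/C(=O)c2c(O)cc(O)c(CC=C(C)C)c2O)cc1 | intermediate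
9 | (2S)-5,7-dihydroxy-2-(4-methoxyphenyl)-6-(3-methylbut-2-en-1-yl)-2,3-dihydro-4H-chromen-4-one | COc1ccc([C@@H]2CC(=O)c3c(cc(O)c(CC=C(C)C)c3O)O2)cc1 | target

## Count and risks
Total step count: 3. Longest linear sequence: 3 (1 to 3 to 6 to 9).

**Step 3 (highest risk).**
- The two ortho hydroxyls of 8 may be told apart only moderately. Uncatalysed closures of 3'-prenylated 2',4',6'-trihydroxychalcones give 6- and 8-prenyl flavanones in comparable amounts.
- Background closure can erode the ee.
- Acidic pyrone residues can switch off the amine catalyst.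
- The fallback sets out from 8 and comes back at 9. It gives up catalyst control and treats the closure as a recyclable isomerisation. Crude 8 is cyclised with NaOAc in refluxing EtOH to racemic 5,7-dihydroxy-4'-methoxy-6-prenylflavanone F1 and racemic 5,7-dihydroxy-4'-methoxy-8-prenylflavanone F2, which are separated on silica. F1 is resolved by preparative supercritical-fluid chromatography on an amylose tris(3,5-dimethylphenylcarbamate) phase into 9 and (2R)-5,7-dihydroxy-4'-methoxy-6-prenylflavanone F3. F2 and F3 are returned to 8 with 50% aq KOH and cold acidification, then cycled again.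

**Step 2.**
- The dianion may add 1,4 to the cinnamate.
- Proton transfer from the product may stall the acylation.
- The fallback sets out from 3 and comes back at 6. It replaces acylation by aldol addition and oxidation. Dianion 5 is added at −78 °C to commercial (E)-4-methoxycinnamaldehyde, which reacts only in the 1,2 sense and needs no sacrificial base. This gives racemic 4-hydroxy-6-[(3E)-2-hydroxy-4-(4-methoxyphenyl)but-3-en-1-yl]-3-(3-methylbut-2-en-1-yl)-2H-pyran-2-one F4. Its allylic alcohol is oxidised with MnO2 in CH2Cl2 to 6.

**Step 1.**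
- O-alkylation, a second prenylation at C3 or the branched 1,1-dimethylallyl isomer may compete.
- The fallback sets out from 2 and comes back at 3. It builds the pyrone around the prenyl group instead of prenylating the ring. Methyl acetoacetate (NaH, Pd(PPh3)4, THF) is allylated with 2 to methyl 2-acetyl-5-methylhex-4-enoate F5. Its dianion (NaH, then n-BuLi) is acetylated at the terminal carbon with N-methoxy-N-methylacetamide to give methyl 2-(3-methylbut-2-en-1-yl)-3,5-dioxohexanoate F6. DBU in refluxing toluene then lactonises F6 to 3.

## Further compounds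
F1 | step 3 | racemic 5,7-dihydroxy-2-(4-methoxyphenyl)-6-(3-methylbut-2-en-1-yl)-2,3-dihydro-4H-chromen-4-one | COc1ccc(C2CC(=O)c3c(cc(O)c(CC=C(C)C)c3O)O2)cc1
F2 | step 3 | racemic 5,7-dihydroxy-2-(4-methoxyphenyl)-8-(3-methylbut-2-en-1-yl)-2,3-dihydro-4H-chromen-4-one | COc1ccc(C2CC(=O)c3c(O)cc(O)c(CC=C(C)C)c3O2)cc1
F3 | step 3 | (2R)-5,7-dihydroxy-2-(4-methoxyphenyl)-6-(3-methylbut-2-en-1-yl)-2,3-dihydro-4H-chromen-4-one | COc1ccc([C@H]2CC(=O)c3c(cc(O)c(CC=C(C)C)c3O)O2)cc1
F4 | step 2 | racemic 4-hydroxy-6-[(3E)-2-hydroxy-4-(4-methoxyphenyl)but-3-en-1-yl]-3-(3-methylbut-2-en-1-yl)-2H-pyran-2-one | COc1ccc(/C=C/C(O)CC2=CC(O)=C(CC=C(C)C)C(=O)O2)cc1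
F5 | step 1 | methyl 2-acetyl-5-methylhex-4-enoate (racemic) | COC(=O)C(CC=C(C)C)C(C)=O
F6 | step 1 | methyl 2-(3-methylbut-2-en-1-yl)-3,5-dioxohexanoate (racemic) | COC(=O)C(CC=C(C)C)C(=O)CC(C)=O
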